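The constants used here were chosen freely; what happens was integrated by code.

I started with the easy step, which was to follow a single catalyst intermediate and ask where it goes.

| setting | ash | oak | birch |
|---|---|---|---|
| substrate | 0.20 M | 0.20 M (fed, over 12.5 h) | 0.20 M |
| capture agent | 0.0600 M | 0.0600 M | 0.0600 M |
| free catalyst | 1.7 mM | 1.7 mM | 1.7 mM |
| remark | a single well-mixed tank run continuously and read at steady state, 25 h in it on average | a stirred flask in which substrate is dosed at a steady rate over 12.5 h without added volume, worked up at 25 h | a closed flask charged with all of it at once and left for 25 h |
| time |  | 25 h | 25 h |

    substrate + free catalyst ⇌ catalyst intermediate (K1 = 6.6 M⁻¹, k1 = 5.9 M⁻¹ min⁻¹)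
    catalyst intermediate → free catalyst + target (k2 = 0.38 min⁻¹)
    catalyst intermediate + capture agent → trapped intermediate (k3 = 0.68 M⁻¹ min⁻¹)

- the set-up with the highest share of target in all that became target or trapped intermediate, at the outlet or at the end ("none" if the first two lie within 2 percentage points) (ash / oak / birch / none)
- share of target in all that became target or trapped intermediate, at the outlet or at the end, ash
- share of target in all that became target or trapped intermediate, at the outlet or at the end, oak
- share of target in all that became target or trapped intermediate, at the outlet or at the end, birch

- the stated concentrations are those of everything mixed, before any reaction; amounts are the same in each set-up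
- the feed brings no volume worth counting
- run time (oak): 25 h

Step 2 makes target and step 3 makes trapped intermediate, both from that same catalyst intermediate, so I compared their rates, k2 against k3 times c(capture agent). I kept the constants together as the branching level, the c(capture agent) at which the two steps go equally fast, 0.559 M. Divided by c(capture agent), it gives the selectivity factor B, and the share of target is B/(1+B); c(substrate) does not appear in it.

With the capture agent as charged, B was 9.31 and the share 90.3%. Then I put that answer back. A catalyst that ends trapped takes 1.7 mM of capture agent, 2.83% of its charge, and by then has made 15.8 mM of target, less than the 0.20 M of substrate. Target grows evenly as capture agent falls, so for the closed flasks, oak and birch, I took the level half a catalyst charge down, which gave B = 9.45 and a share of 90.4%. Ash, read at steady state, works at its outlet level, a full catalyst charge down, which gave me 90.6%.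

Now the question turned round. For a winner, two set-ups had to stand 2 percentage points apart, and near this share that asks for a difference of 23.1% in c(capture agent). My working levels for ash and for oak and birch differ by half a catalyst charge, 1.44% of the level in oak and birch, short by a factor of 16.0. So I committed to none.

The forecast said none, with 90.5% for ash, 90.4% for oak and 90.4% for birch, on the ground that “substrate level or dosing cannot change it”. For ash, my own figure was 90.6% against its 90.5%.

The simulation gave none, with 90.5% for ash, 90.4% for oak and 90.4% for birch. In oak, the rate of step 2 over that of step 3, both as uses of catalyst intermediate, read 9.4 at 3.21 h, and the branching level divided by that reading puts c(capture agent) at 0.0595 M. The neighbouring flask is oak with 0.024 M of capture agent. There the same reckoning gave B = 24.1, a share of 96.0% and target at 20.5% of the substrate charged. That flask gave a share of 96.0%, with target at 20.5% of the substrate charged.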